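**Plan**
1. The target is (S)-glycerol 1-acetate whose O-2 carries (13R)-ent-labd-8-en-15-oic acid (5R,10R, trans-decalin); labdane numbering is used throughout.
2. Retrosynthetic cuts, in order: benzyl ether on glycerol O-3; C9–C11 (sp2–sp3 coupling of a C9 enol triflate with the complete glyceride side chain); triflate back to a C9 ketone; C6–C7 (ring B); C9–C10 (allylboration of methacrolein); glyceride ester O–C15.
3. Forward: ring A is bought as β-cyclocitral. A γ-selective allylboration joins C9 to C10, making the quaternary C10 and an exocyclic C5=C6 alkene. Ring B is then closed by a C7 radical bonding to C6, and the side chain is joined last at C9.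
4. Structural basis: C5 lies between the fully substituted C4 and C10, so the radical can only bond at C6 (6-endo), and the resulting C5 radical is reduced anti to the C10 methyl (trans fusion). Because C10 is quaternary, the C9 ketone enolises only toward C8, which fixes the tetrasubstituted C8=C9 alkene.
5. Stereochemistry: C10 is set by a chiral phosphoric acid catalyst (step 3) and C5 is relayed from C10 (step 6). The transient C9 and C8 centres are erased (steps 7, 8). C13 and glycerol C2 are bought.

Key step: step 6

Remark: β-cyclocitral, methacrolein, methyl hydrogen (R)-3-methylglutarate and (R)-3-(benzyloxy)propane-1,2-diol are taken as purchasable. Atom numbers in the text are labdane numbers (ring A: C1–C5, C10; ring B: C5–C10; C17 on C8, C20 on C10; side chain C11–C16).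

**Step 1**
Reactants: 1 β-cyclocitral (2,6,6-trimethylcyclohex-1-ene-1-carbaldehyde)
Product: 2 β-cyclogeraniol, (2,6,6-trimethylcyclohex-1-en-1-yl)methanol
Conditions: NaBH4, MeOH, 0 °C
Reagents that add atoms: none
Why: Borohydride 1,2-reduction of the hindered enal gives the primary allylic alcohol; no stereocentre is formed.

**Step 2**
Reactants: 2 β-cyclogeraniol
Product: 3 4,4,5,5-tetramethyl-2-[(2,6,6-trimethylcyclohex-1-en-1-yl)methyl]-1,3,2-dioxaborolane
Conditions: B2pin2, Pd(MeCN)4(BF4)2 (5 mol %), DMSO/MeOH, 50 °C
Reagents that add atoms: bis(pinacolato)diboron, CC1(C)OB(OC1(C)C)B1OC(C)(C)C(C)(C)O1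
Why: Palladium-catalysed allylic borylation (Miyaura-type, used directly on the allylic alcohol) through an η3-allylpalladium species should place boron on the unsubstituted terminus C6, so that the fully substituted C10 becomes the γ-carbon of the reagent.

**Step 3**
Reactants: 3 the allylboronate; 4 methacrolein (2-methylprop-2-enal)
Product: 6 (1S)-2-methyl-1-[(1R)-1,3,3-trimethyl-2-methylidenecyclohexyl]prop-2-en-1-ol, via O-pinacolboryl ether 5 (not isolated)
Conditions: (R)-3,3'-bis(2,4,6-triisopropylphenyl)-1,1'-binaphthyl-2,2'-diyl hydrogen phosphate (10 mol %), 4 Å MS, toluene, −30 → 0 °C; aq. NaHCO3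
Reagents that add atoms: none
Why: Chiral phosphoric acid catalysed allylboration of an aldehyde with a γ,γ-disubstituted allylboronate proceeds through a closed chair transition state with the isopropenyl group equatorial; it joins C9 to the γ-carbon C10 (quaternary centre, alkene moved to exocyclic C5=C6), the (R)-acid is expected by analogy with other aldehydes to select the Re face (carbinol 1S; the antipodal acid would be used if the sense proved opposite), and the C10 methyl, being cis to the CH2B group and therefore axial in the chair, then fixes C10 as R.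

**Step 4**
Reactants: 6 the dienol
Product: 8 (1S)-2-methyl-1-[(1R)-1,3,3-trimethyl-2-methylidenecyclohexyl]propane-1,3-diol, via bis(9-BBN) adduct 7 (not isolated)
Conditions: 9-BBN (2.5 equiv), THF, 0 °C → rt; NaOH, H2O2, 0 °C
Reagents that add atoms: hydrogen peroxide, OO
Why: Hydroboration–oxidation with 9-BBN should take the unhindered isopropenyl group anti-Markovnikov and leave the C5=C6 methylidene, shielded by the quaternary C4 and C10, untouched; the new C8 centre is not controlled because step 8 destroys it.

**Step 5**
Reactants: 8 the diol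
Product: 9 (1S)-3-iodo-2-methyl-1-[(1R)-1,3,3-trimethyl-2-methylidenecyclohexyl]propan-1-ol
Conditions: I2, PPh3, imidazole, CH2Cl2, 0 °C
Reagents that add atoms: iodine, II
Why: Appel-type iodination is selective for the primary hydroxyl; the secondary C9 hydroxyl next to the quaternary carbon should not react.

**Step 6**
Reactants: 9 the iodo alcohol
Product: 10 (1S,4aR,8aR)-2,5,5,8a-tetramethyldecahydronaphthalen-1-ol
Conditions: Bu3SnH (syringe pump), AIBN, benzene (0.01 M), 80 °C
Reagents that add atoms: none
Why: The stannyl radical abstracts iodine from C7, and the primary C7 radical adds to the CH2 terminus (C6) of the exocyclic C5=C6 alkene, which closes ring B in the 6-endo-trig mode and leaves a tertiary radical at C5 that takes a hydrogen atom from Bu3SnH. The closest known reaction type is the tin hydride mediated cyclisation of 5-substituted hex-5-enyl radicals, in which a substituent on the inner alkene carbon turns the closure from 5-exo to 6-endo. Here the 5-exo alternative would have to form a bond at C5 between the two fully substituted carbons C4 and C10, so bonding at C6 is the only open path. The new stereocentre C5 is set in the hydrogen transfer: one face of the ring-fusion radical is shielded by the axial C10 methyl and the axial C4 methyl, hydrogen is delivered to the other face, and the trans-fused (4aR,8aR) decalin, also the more stable fusion, should result. Cyclisation must outrun direct reduction of the C7 radical, which is secured by a low stannane concentration; the free C9 hydroxyl and the epimeric C8 centre do not interfere and are erased in steps 7 and 8.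

**Step 7**
Reactants: 10 the decalinol
Product: 11 (4aR,8aR)-2,5,5,8a-tetramethyloctahydronaphthalen-1(2H)-one
Conditions: Dess–Martin periodinane, NaHCO3, CH2Cl2, rt
Reagents that add atoms: none
Why: Dess–Martin oxidation of the hindered secondary alcohol removes the C9 stereocentre, which has served its purpose as the partner of C10 in step 3.

**Step 8**
Reactants: 11 the ketone
Product: 13 (4aR,8aR)-2,5,5,8a-tetramethyl-3,4,4a,5,6,7,8,8a-octahydronaphthalen-1-yl trifluoromethanesulfonate, via potassium enolate 12 (not isolated)
Conditions: KN(SiMe3)2, THF, −78 → 0 °C; PhNTf2, −78 °C → rt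
Reagents that add atoms: N-phenylbis(trifluoromethanesulfonimide), O=S(=O)(N(c1ccccc1)S(=O)(=O)C(F)(F)F)C(F)(F)F
Why: Because C10 is quaternary the ketone can enolise only toward C8, so enol triflate formation places the future tetrasubstituted alkene at C8=C9 without regiochemical choice and erases the C8 centre.

**Step 9**
Reactants: 14 (3R)-5-methoxy-3-methyl-5-oxopentanoic acid (methyl hydrogen (R)-3-methylglutarate)
Product: 16 (4R)-4-methyloxan-2-one, via hydroxy ester 15 (not isolated)
Conditions: BH3·SMe2, THF, 0 °C → rt; MeOH; TsOH (cat.), CH2Cl2, rt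
Reagents that add atoms: none
Why: Borane reduces the carboxylic acid chemoselectively beside the methyl ester and acid-catalysed lactonisation follows; the stereocentre (C13 of the target) comes unchanged from the purchased half-ester.

**Step 10**
Reactants: 16 the lactone
Product: 18 (3S)-5-iodo-3-methylpentanoic acid, via trimethylsilyl ester 17 (not isolated)
Conditions: Me3SiI, CH2Cl2, rt; H2O
Reagents that add atoms: iodotrimethylsilane, C[Si](C)(C)I
Why: Silyl iodide ring-opening of a lactone to an ω-iodo acid (SN2 attack of iodide at the primary O-alkyl carbon); the stereocentre is not involved and its descriptor changes only through the priority of iodine.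

**Step 11**
Reactants: 19 (2R)-3-(benzyloxy)propane-1,2-diol
Product: 20 (2S)-3-(benzyloxy)-2-hydroxypropyl acetate
Conditions: AcCl, 2,4,6-collidine, CH2Cl2, −78 °C
Reagents that add atoms: acetyl chloride, CC(=O)Cl
Why: Selective acylation of the primary hydroxyl of a 1,2-diol with acetyl chloride and a hindered pyridine base at low temperature; the bought glycerol stereocentre is untouched.

**Step 12**
Reactants: 18 the iodo acid; 20 the glycerol monoacetate
Product: 21 (2S)-1-(acetyloxy)-3-(benzyloxy)propan-2-yl (3S)-5-iodo-3-methylpentanoate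
Conditions: DCC, DMAP (cat.), CH2Cl2, 0 °C
Reagents that add atoms: none
Why: Steglich esterification of the secondary hydroxyl under mild, cold conditions, chosen to limit 1,2-acetyl migration and relactonisation of the iodo acid.

**Step 13**
Reactants: 21 the iodo ester; 13 the enol triflate
Product: 23 (2S)-1-(acetyloxy)-3-(benzyloxy)propan-2-yl (3R)-3-methyl-5-[(4aR,8aR)-2,5,5,8a-tetramethyl-3,4,4a,5,6,7,8,8a-octahydronaphthalen-1-yl]pentanoate, via alkylzinc iodide 22 (not isolated)
Conditions: Zn dust, LiCl, THF, 40 °C; then 13, Pd(dppf)Cl2 (5 mol %), THF/NMP, 60 °C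
Reagents that add atoms: none
Why: Negishi sp3–sp2 cross-coupling: LiCl-assisted zinc insertion gives an ester-tolerant alkylzinc iodide that should couple with the 2,6,6-trisubstituted cyclohexenyl-type triflate under a bidentate-phosphine palladium catalyst that suppresses β-hydride elimination, forming C9–C11 and leaving the alkene where the triflate placed it.

**Step 14**
Reactants: 23 the benzyl ether
Product: 24 (2S)-1-(acetyloxy)-3-hydroxypropan-2-yl (3R)-3-methyl-5-[(4aR,8aR)-2,5,5,8a-tetramethyl-3,4,4a,5,6,7,8,8a-octahydronaphthalen-1-yl]pentanoate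
Conditions: H2 (1 atm), Pd/C (10 wt %), EtOAc, rt
Reagents that add atoms: none
Why: Hydrogenolysis of the benzyl ether under neutral conditions should avoid acyl migration in the 1,2-diacylglycerol, and the hindered tetrasubstituted C8=C9 alkene is not expected to be reduced at atmospheric pressure.

**Compound list**
1 | β-cyclocitral | CC1=C(C=O)C(C)(C)CCC1 | starting material
2 | β-cyclogeraniol | CC1=C(CO)C(C)(C)CCC1 | intermediate
3 | 4,4,5,5-tetramethyl-2-[(2,6,6-trimethylcyclohex-1-en-1-yl)methyl]-1,3,2-dioxaborolane | CC1=C(CB2OC(C)(C)C(C)(C)O2)C(C)(C)CCC1 | intermediate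
4 | methacrolein | CC(=C)C=O | starting material
5 | O-pinacolboryl ether of 6 | C=C(C)[C@H](OB1OC(C)(C)C(C)(C)O1)[C@]1(C)CCCC(C)(C)C1=C | intermediate (not isolated)
6 | (1S)-2-methyl-1-[(1R)-1,3,3-trimethyl-2-methylidenecyclohexyl]prop-2-en-1-ol | C=C(C)[C@H](O)[C@]1(C)CCCC(C)(C)C1=C | intermediate
7 | bis(9-borabicyclo[3.3.1]nonan-9-yl) adduct of 6 (B on the terminal carbon and on oxygen; C2 epimers) | C(B1C2CCCC1CCC2)C(C)[C@H](OB1C2CCCC1CCC2)[C@]1(C)CCCC(C)(C)C1=C | intermediate (not isolated)
8 | (1S)-2-methyl-1-[(1R)-1,3,3-trimethyl-2-methylidenecyclohexyl]propane-1,3-diol (C2 epimers) | OCC(C)[C@H](O)[C@]1(C)CCCC(C)(C)C1=C | intermediate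
9 | (1S)-3-iodo-2-methyl-1-[(1R)-1,3,3-trimethyl-2-methylidenecyclohexyl]propan-1-ol (C2 epimers) | ICC(C)[C@H](O)[C@]1(C)CCCC(C)(C)C1=C | intermediate
10 | (1S,4aR,8aR)-2,5,5,8a-tetramethyldecahydronaphthalen-1-ol (C2 epimers) | O[C@H]1C(C)CC[C@@H]2C(C)(C)CCC[C@@]12C | intermediate
11 | (4aR,8aR)-2,5,5,8a-tetramethyloctahydronaphthalen-1(2H)-one (C2 epimers) | O=C1C(C)CC[C@@H]2C(C)(C)CCC[C@@]12C | intermediate
12 | potassium enolate of 11 | [K+].[O-]C1=C(C)CC[C@@H]2C(C)(C)CCC[C@@]12C | intermediate (not isolated)
13 | (4aR,8aR)-2,5,5,8a-tetramethyl-3,4,4a,5,6,7,8,8a-octahydronaphthalen-1-yl trifluoromethanesulfonate | FC(F)(F)S(=O)(=O)OC1=C(C)CC[C@@H]2C(C)(C)CCC[C@@]12C | intermediate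
14 | (3R)-5-methoxy-3-methyl-5-oxopentanoic acid | COC(=O)C[C@H](C)CC(=O)O | starting material
15 | methyl (3R)-5-hydroxy-3-methylpentanoate | COC(=O)C[C@H](C)CCO | intermediate (not isolated)
16 | (4R)-4-methyloxan-2-one | O=C1C[C@H](C)CCO1 | intermediate
17 | trimethylsilyl (3S)-5-iodo-3-methylpentanoate | C[Si](C)(C)OC(=O)C[C@H](C)CCI | intermediate (not isolated)
18 | (3S)-5-iodo-3-methylpentanoic acid | OC(=O)C[C@H](C)CCI | intermediate
19 | (2R)-3-(benzyloxy)propane-1,2-diol | OC[C@H](COCc1ccccc1)O | starting material
20 | (2S)-3-(benzyloxy)-2-hydroxypropyl acetate | CC(=O)OC[C@H](COCc1ccccc1)O | intermediate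
21 | (2S)-1-(acetyloxy)-3-(benzyloxy)propan-2-yl (3S)-5-iodo-3-methylpentanoate | CC(=O)OC[C@H](COCc1ccccc1)OC(=O)C[C@H](C)CCI | intermediate
22 | [(3S)-5-{[(2S)-1-(acetyloxy)-3-(benzyloxy)propan-2-yl]oxy}-3-methyl-5-oxopentyl](iodo)zinc | CC(=O)OC[C@H](COCc1ccccc1)OC(=O)C[C@H](C)CC[Zn]I | intermediate (not isolated)
23 | (2S)-1-(acetyloxy)-3-(benzyloxy)propan-2-yl (3R)-3-methyl-5-[(4aR,8aR)-2,5,5,8a-tetramethyl-3,4,4a,5,6,7,8,8a-octahydronaphthalen-1-yl]pentanoate | CC(=O)OC[C@H](COCc1ccccc1)OC(=O)C[C@H](C)CCC1=C(C)CC[C@@H]2C(C)(C)CCC[C@@]12C | intermediate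
24 | (2S)-1-(acetyloxy)-3-hydroxypropan-2-yl (3R)-3-methyl-5-[(4aR,8aR)-2,5,5,8a-tetramethyl-3,4,4a,5,6,7,8,8a-octahydronaphthalen-1-yl]pentanoate | CC(=O)OC[C@H](CO)OC(=O)C[C@H](C)CCC1=C(C)CC[C@@H]2C(C)(C)CCC[C@@]12C | target

Total step count: 14. Longest linear sequence: 10 steps (steps 1–8, 13, 14).

**Steps most likely to fail**

Step 3. What may go wrong is slow γ-addition at the congested ring carbon and incomplete discrimination of the aldehyde faces by the catalyst. The fallback sets out from boronate 3 and comes back at diol 8; it buys the controlling stereocentre instead of using a catalyst. Methyl (S)-3-hydroxy-2-methylpropanoate is silylated (t-BuMe2SiCl, imidazole) to methyl (2S)-3-[(tert-butyldimethylsilyl)oxy]-2-methylpropanoate F1 and half-reduced (i-Bu2AlH, −78 °C) to (2S)-3-[(tert-butyldimethylsilyl)oxy]-2-methylpropanal F2. Heating 3 with F2 in toluene without catalyst should go through the same chair transition state. The C10 methyl that is cis to the CH2B group is axial there and disfavours the rotamer that leads to the 1,2-syn adduct, so the 1,2-anti adduct (carbinol against α-methyl) is expected, first as its O-pinacolboryl ether F3 and after hydrolysis as (1S,2S)-3-[(tert-butyldimethylsilyl)oxy]-2-methyl-1-[(1R)-1,3,3-trimethyl-2-methylidenecyclohexyl]propan-1-ol F4. F4 is separated from minor diastereomers by chromatography; Bu4NF then gives diol 8 as its single (2S) epimer, which enters step 5, and the hydroboration of step 4 is no longer needed.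

Step 6. What may go wrong is reduction of the C7 radical by the stannane before ring closure, and incomplete face selectivity in the hydrogen transfer to C5. The fallback sets out from dienol 6 and comes back at ketone 11; it closes the same bond by a polar path. Dess–Martin oxidation of 6 gives 2-methyl-1-[(1R)-1,3,3-trimethyl-2-methylidenecyclohexyl]prop-2-en-1-one F5. With EtAlCl2 in CH2Cl2 at −78 °C the exocyclic alkene should add through C6 to the activated enone terminus C7 (enone-initiated cation–olefin cyclisation, 6-endo), and the C5 cation loses a C6 proton to give (8aR)-2,5,5,8a-tetramethyl-3,5,6,7,8,8a-hexahydronaphthalen-1(2H)-one F6. Hydrogenation of the C5=C6 alkene (H2, Pd/C, EtOAc) from the face opposite the C10 methyl then gives the trans-fused ketone 11.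

Step 13. What may go wrong is slow oxidative addition into the hindered triflate, with protodemetalation or β-hydride elimination of the alkylzinc partner taking over. The fallback sets out from iodo ester 21 and comes back at 23; the sp3 nucleophile is made by hydroboration instead of metal insertion. Dehydroiodination of 21 (DBU, toluene, 80 °C) gives (2S)-1-(acetyloxy)-3-(benzyloxy)propan-2-yl (3S)-3-methylpent-4-enoate F7. Hydroboration with 9-BBN in THF gives (2S)-1-(acetyloxy)-3-(benzyloxy)propan-2-yl (3R)-5-(9-borabicyclo[3.3.1]nonan-9-yl)-3-methylpentanoate F8, which is used without isolation in a B-alkyl Suzuki–Miyaura coupling with triflate 13 (Pd(dppf)Cl2, AsPh3, Cs2CO3, DMF/THF/H2O, rt) to give 23.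

**Further compounds**
F1 | step 3 | methyl (2S)-3-[(tert-butyldimethylsilyl)oxy]-2-methylpropanoate | COC(=O)[C@@H](C)CO[Si](C)(C)C(C)(C)C
F2 | step 3 | (2S)-3-[(tert-butyldimethylsilyl)oxy]-2-methylpropanal | O=C[C@@H](C)CO[Si](C)(C)C(C)(C)C
F3 | step 3 | O-pinacolboryl ether of F4 | CC(C)(C)[Si](C)(C)OC[C@H](C)[C@H](OB1OC(C)(C)C(C)(C)O1)[C@]1(C)CCCC(C)(C)C1=C
F4 | step 3 | (1S,2S)-3-[(tert-butyldimethylsilyl)oxy]-2-methyl-1-[(1R)-1,3,3-trimethyl-2-methylidenecyclohexyl]propan-1-ol | CC(C)(C)[Si](C)(C)OC[C@H](C)[C@H](O)[C@]1(C)CCCC(C)(C)C1=C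
F5 | step 6 | 2-methyl-1-[(1R)-1,3,3-trimethyl-2-methylidenecyclohexyl]prop-2-en-1-one | CC(=C)C(=O)[C@]1(C)CCCC(C)(C)C1=C
F6 | step 6 | (8aR)-2,5,5,8a-tetramethyl-3,5,6,7,8,8a-hexahydronaphthalen-1(2H)-one | O=C1C(C)CC=C2C(C)(C)CCC[C@@]12C
F7 | step 13 | (2S)-1-(acetyloxy)-3-(benzyloxy)propan-2-yl (3S)-3-methylpent-4-enoate | CC(=O)OC[C@H](COCc1ccccc1)OC(=O)C[C@H](C)C=C
F8 | step 13 | (2S)-1-(acetyloxy)-3-(benzyloxy)propan-2-yl (3R)-5-(9-borabicyclo[3.3.1]nonan-9-yl)-3-methylpentanoate | CC(=O)OC[C@H](COCc1ccccc1)OC(=O)C[C@H](C)CCB1C2CCCC1CCC2
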